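Rings are lettered A to H from the 3,5-dihydroxyphenoxy end. Ring C bears oxygen at C2, C4 (bridge to ring D) and C6, and the ring B oxygen at C1. This is the carbon–oxygen pattern of a folded triketide, so ring C is built last by disconnecting C1–C2 instead of arylating the crowded C1 oxygen. The precursor is a 2-pyrone carrying the D–H pentamer as its 4-aryloxy group and the AB dimer as its 6-(aryloxymethyl) group. A hindered alkoxide opens the lactone and the OCH2 carbanion attacks the former lactone carbonyl. One operation turns the heterocycle into the benzene ring with both ether bridges already in place. Methyl ethers are cleaved at the end.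

Key step: step 14

Remark: the target has no stereocentre and its diaryl ether bonds are taken to rotate freely, so the only stereodescriptor in the route is the alkene geometry of the ring-opened intermediate of the key step.

Step 1
Reactants: 1 4-bromo-2,6-dimethoxyphenol; 2 (3,4,5-trimethoxyphenyl)boronic acid
Product: 3 5-(4-bromo-2,6-dimethoxyphenoxy)-1,2,3-trimethoxybenzene
Conditions: Cu(OAc)2 (2 equiv), pyridine, 4 Å MS, CH2Cl2, dry air, rt
Reagents that add atoms: none
Why: Chan–Lam oxidative O-arylation accepts phenols flanked by two ortho substituents and runs at room temperature, where the aryl bromide is inert to copper, so the C–Br handle needed in steps 3 and 5 is kept.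

Step 2
Reactants: 3 5-(4-bromo-2,6-dimethoxyphenoxy)-1,2,3-trimethoxybenzene
Product: 4 6-(4-bromo-2,6-dimethoxyphenoxy)-2,3,4-trimethoxybenzaldehyde
Conditions: POCl3, DMF, 0 to 60 °C; then H2O
Reagents that add atoms: N,N-dimethylformamide CN(C)C=O; water O
Why: Vilsmeier–Haack formylation should select the ring with four oxygen donors, whose two free positions are equivalent (ortho to the aryloxy group, para to a methoxy group), because the other ring is deactivated by bromine and resembles the sluggish 5-bromo-1,2,3-trimethoxybenzene; the aldehyde serves as a latent phenol oxygen.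

Step 3
Reactants: 5 2,4,6-trimethoxyphenol; 4 6-(4-bromo-2,6-dimethoxyphenoxy)-2,3,4-trimethoxybenzaldehyde
Product: 6 FGH aldehyde 6-[2,6-dimethoxy-4-(2,4,6-trimethoxyphenoxy)phenoxy]-2,3,4-trimethoxybenzaldehyde
Conditions: CuI (10 mol %), picolinic acid (20 mol %), K3PO4, DMSO, 90 °C, argon
Reagents that add atoms: none
Why: Ligand-accelerated Ullmann diaryl ether coupling uses the hindered partner as phenoxide and the unhindered partner (bromine between two hydrogens) as halide, the pairing this catalysis handles best, and the non-enolisable aldehyde is untouched by K3PO4.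

Step 4
Reactants: 6 FGH aldehyde
Product: 8 FGH phenol 6-[2,6-dimethoxy-4-(2,4,6-trimethoxyphenoxy)phenoxy]-2,3,4-trimethoxyphenol, via FGH aryl formate 7 (not isolated)
Conditions: mCPBA, CH2Cl2, 0 °C to rt; aq NaHCO3 wash; then K2CO3 (cat.), MeOH, rt
Reagents that add atoms: 3-chloroperoxybenzoic acid OOC(=O)c1cccc(Cl)c1
Why: Baeyer–Villiger oxidation of an electron-rich benzaldehyde with two ortho oxygen substituents proceeds by aryl migration to the formate, which base-catalysed methanolysis converts into the free phenol.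

Step 5
Reactants: 8 FGH phenol; 4 6-(4-bromo-2,6-dimethoxyphenoxy)-2,3,4-trimethoxybenzaldehyde
Product: 9 DEFGH aldehyde (compound 4 with bromine replaced by the aryloxy group of 8)
Conditions: CuI (20 mol %), picolinic acid (40 mol %), K3PO4, DMSO, 100 °C, argon
Reagents that add atoms: none
Why: The same Ullmann ether coupling as in step 3 (hindered phenoxide, unhindered bromide) lets a second copy of building block 4 add rings D and E together.

Step 6
Reactants: 9 DEFGH aldehyde
Product: 11 DEFGH phenol (free hydroxyl on C1 of ring D), via DEFGH aryl formate 10 (not isolated)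
Conditions: mCPBA, CH2Cl2, 0 °C to rt; aq NaHCO3 wash; then K2CO3 (cat.), MeOH, rt
Reagents that add atoms: 3-chloroperoxybenzoic acid OOC(=O)c1cccc(Cl)c1
Why: Baeyer–Villiger oxidation and formate methanolysis as in step 4 act on the only carbonyl group present and reveal the ring D oxygen that will sit on C4 of ring C.

Step 7
Reactants: 12 2-bromo-3,4,5-trimethoxybenzaldehyde; 13 3,5-dimethoxyphenol
Product: 14 AB aldehyde 2-(3,5-dimethoxyphenoxy)-3,4,5-trimethoxybenzaldehyde
Conditions: CuI (10 mol %), picolinic acid (20 mol %), K3PO4, DMSO, 100 °C, argon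
Reagents that add atoms: none
Why: Ullmann ether coupling of an unhindered phenoxide with a bromide that is activated, and able to bind copper, through its ortho formyl group is the type of coupling long used on 2-bromo-3,4,5-trimethoxybenzoyl derivatives.

Step 8
Reactants: 14 AB aldehyde
Product: 16 AB phenol 2-(3,5-dimethoxyphenoxy)-3,4,5-trimethoxyphenol, via AB aryl formate 15 (not isolated)
Conditions: mCPBA, CH2Cl2, 0 °C to rt; aq NaHCO3 wash; then K2CO3 (cat.), MeOH, rt
Reagents that add atoms: 3-chloroperoxybenzoic acid OOC(=O)c1cccc(Cl)c1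
Why: Baeyer–Villiger oxidation with aryl migration is favoured by the ortho aryloxy and para methoxy donors, and methanolysis of the formate frees the ring B oxygen destined for C1 of ring C.

Step 9
Reactants: 16 AB phenol; 17 2-chloro-N-methoxy-N-methylacetamide
Product: 18 2-[2-(3,5-dimethoxyphenoxy)-3,4,5-trimethoxyphenoxy]-N-methoxy-N-methylacetamide
Conditions: K2CO3, DMF, 60 °C
Reagents that add atoms: none
Why: Williamson alkylation of a phenoxide with an activated primary chloride brings in the future C1 of ring C already bound to the ring B oxygen, so no radical or electrophilic bromination of a pyrone methyl group has to be run beside electron-rich arenes.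

Step 10
Reactants: 19 2,2,6-trimethyl-4H-1,3-dioxin-4-one; 18 AB-oxy N-methoxy-N-methylacetamide
Product: 21 6-{3-[2-(3,5-dimethoxyphenoxy)-3,4,5-trimethoxyphenoxy]-2-oxopropyl}-2,2-dimethyl-4H-1,3-dioxin-4-one, via lithium dienolate 20 (not isolated)
Conditions: 19, LiN(SiMe3)2, THF, −78 °C; then 18, −78 to −20 °C; 1 M HCl
Reagents that add atoms: none
Why: Crossed Claisen acylation of the dioxinone dienolate at its gamma carbon by a Weinreb amide stops at the ketone stage because the chelated tetrahedral adduct survives until the acidic quench.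

Step 11
Reactants: 21 keto dioxinone
Product: 23 6-{[2-(3,5-dimethoxyphenoxy)-3,4,5-trimethoxyphenoxy]methyl}-4-hydroxy-2H-pyran-2-one, via acylketene 22 (not isolated)
Conditions: toluene, 110 °C
Reagents that add atoms: none
Why: Retro-hetero-Diels–Alder loss of acetone gives an acylketene that is trapped by the enol oxygen of the remote ketone, the standard entry to 6-substituted 4-hydroxy-2-pyrones.

Step 12
Reactants: 23 4-hydroxy-2-pyrone
Product: 24 4-bromo-6-{[2-(3,5-dimethoxyphenoxy)-3,4,5-trimethoxyphenoxy]methyl}-2H-pyran-2-one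
Conditions: Bu4NBr, P2O5, toluene, 90 °C
Reagents that add atoms: tetrabutylammonium bromide CCCC[N+](CCCC)(CCCC)CCCC.[Br-]
Why: Dehydrative bromination of a vinylogous acid (O-phosphorylation, then addition–elimination by bromide) is the method used on triacetic acid lactone, and it involves neither electrophilic bromine nor a formylating species that could attack rings A and B.

Step 13
Reactants: 24 4-bromo-2-pyrone; 11 DEFGH phenol
Product: 25 4-(DEFGH aryloxy)-6-[(AB aryloxy)methyl]-2H-pyran-2-one
Conditions: K2CO3, MeCN, 50 °C, argon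
Reagents that add atoms: none
Why: Vinylogous acyl substitution (addition–elimination) of a phenoxide at C4 of a 4-bromo-2-pyrone is known with ortho-substituted phenols, C4 lies between two CH groups and is open to the hindered nucleophile, and carbonate is too weak to deprotonate the OCH2 group to any extent.

Step 14
Reactants: 25 4-(DEFGH aryloxy)-6-[(AB aryloxy)methyl]-2H-pyran-2-one
Product: 27 octamer octadecamethyl ether having both ring C hydroxyls free, via ring-opened tert-butyl keto ester 26 (not isolated)
Conditions: KOtBu (4 equiv), THF, 0 to 50 °C, argon; then 1 M HCl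
Reagents that add atoms: none
Why: Proposed new method: tert-butoxide adds to the lactone carbonyl C2 and the C2–O1 bond breaks to give keto ester 26, in which the former ring double bond C3=C4 holds the ester arm and the CH2C(=O) arm cis (this is the E isomer by the sequence rule, because the aryloxy oxygen on C4 outranks C5). The terminal OCH2 group, acidified by the ketone and the ring B aryloxy group, is deprotonated in equilibrium and its carbanion attacks the ester in a 6-(enolendo)-exo-trig Claisen (Dieckmann-type) closure that forms C1–C2 of ring C; loss of tert-butoxide and double enolisation give the resorcinol dianion, an irreversible sink that also drains the reversible relactonisation. The closest known reaction types are the alkoxide-induced isomerisation of 4-alkoxy-6-methyl-2-pyrones to phloroglucinol monoethers and the rearrangement of enol lactones such as 3-benzylidenephthalide to cyclic 1,3-diones, neither of which has been run with aryloxy groups at both sites. No stereocentre is formed. The step needs attack at C2 rather than addition–elimination at C4, which would expel the pentamer aryloxide: ring D stands perpendicular to the pyrone so that its two ortho substituents (a methoxy group and the ring E oxygen) cover both faces of C4, and a tertiary alkoxide cannot build the crowded ketal-like adduct there, whereas a small alkoxide such as methoxide could. If tert-butoxide acts only as a base, E1cB cleavage of the same C2–O1 bond from the OCH2 carbanion gives a dienylketene whose carbonyl carbon is attacked by the same carbon, so both channels should lead to 27.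

Step 15
Reactants: 27 octamer octadecamethyl ether
Product: 28 target CNP0319661.0
Conditions: BBr3 (60 equiv), CH2Cl2, −78 °C to rt, argon; then degassed H2O
Reagents that add atoms: none
Why: Lewis-acid ether cleavage by BBr3 removes each methyl group through bromide attack at the methyl carbon, while the seven diaryl ether bonds offer no sp3 carbon for that attack and should stay intact.

Compound list
1 | 4-bromo-2,6-dimethoxyphenol | COc1cc(Br)cc(OC)c1O | starting material
2 | (3,4,5-trimethoxyphenyl)boronic acid | COc1cc(B(O)O)cc(OC)c1OC | starting material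
3 | 5-(4-bromo-2,6-dimethoxyphenoxy)-1,2,3-trimethoxybenzene | COc1cc(Oc2c(OC)cc(Br)cc2OC)cc(OC)c1OC | intermediate
4 | 6-(4-bromo-2,6-dimethoxyphenoxy)-2,3,4-trimethoxybenzaldehyde (two-ring building block, used twice) | COc1cc(Oc2c(OC)cc(Br)cc2OC)c(C=O)c(OC)c1OC | intermediate
5 | 2,4,6-trimethoxyphenol (ring H) | COc1cc(OC)c(O)c(OC)c1 | starting material
6 | FGH aldehyde, 6-[2,6-dimethoxy-4-(2,4,6-trimethoxyphenoxy)phenoxy]-2,3,4-trimethoxybenzaldehyde | COc1cc(Oc2c(OC)cc(Oc3c(OC)cc(OC)cc3OC)cc2OC)c(C=O)c(OC)c1OC | intermediate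
7 | FGH aryl formate (formate ester of 8) | COc1cc(Oc2c(OC)cc(Oc3c(OC)cc(OC)cc3OC)cc2OC)c(OC=O)c(OC)c1OC | intermediate
8 | FGH phenol, 6-[2,6-dimethoxy-4-(2,4,6-trimethoxyphenoxy)phenoxy]-2,3,4-trimethoxyphenol | COc1cc(Oc2c(OC)cc(Oc3c(OC)cc(OC)cc3OC)cc2OC)c(O)c(OC)c1OC | intermediate
9 | DEFGH aldehyde (4 with Br replaced by the aryloxy group of 8) | COc1cc(Oc2c(OC)cc(Oc3c(Oc4c(OC)cc(Oc5c(OC)cc(OC)cc5OC)cc4OC)cc(OC)c(OC)c3OC)cc2OC)c(C=O)c(OC)c1OC | intermediate
10 | DEFGH aryl formate (formate ester of 11) | COc1cc(Oc2c(OC)cc(Oc3c(Oc4c(OC)cc(Oc5c(OC)cc(OC)cc5OC)cc4OC)cc(OC)c(OC)c3OC)cc2OC)c(OC=O)c(OC)c1OC | intermediate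
11 | DEFGH phenol (9 with CHO replaced by OH; hydroxyl on C1 of ring D) | COc1cc(Oc2c(OC)cc(Oc3c(Oc4c(OC)cc(Oc5c(OC)cc(OC)cc5OC)cc4OC)cc(OC)c(OC)c3OC)cc2OC)c(O)c(OC)c1OC | intermediate
12 | 2-bromo-3,4,5-trimethoxybenzaldehyde | COc1cc(C=O)c(Br)c(OC)c1OC | starting material
13 | 3,5-dimethoxyphenol | COc1cc(O)cc(OC)c1 | starting material
14 | AB aldehyde, 2-(3,5-dimethoxyphenoxy)-3,4,5-trimethoxybenzaldehyde | COc1cc(OC)cc(Oc2c(C=O)cc(OC)c(OC)c2OC)c1 | intermediate
15 | AB aryl formate (formate ester of 16) | COc1cc(OC)cc(Oc2c(OC=O)cc(OC)c(OC)c2OC)c1 | intermediate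
16 | AB phenol, 2-(3,5-dimethoxyphenoxy)-3,4,5-trimethoxyphenol | COc1cc(OC)cc(Oc2c(O)cc(OC)c(OC)c2OC)c1 | intermediate
17 | 2-chloro-N-methoxy-N-methylacetamide | CON(C)C(=O)CCl | starting material
18 | 2-[2-(3,5-dimethoxyphenoxy)-3,4,5-trimethoxyphenoxy]-N-methoxy-N-methylacetamide | COc1cc(OC)cc(Oc2c(OCC(=O)N(C)OC)cc(OC)c(OC)c2OC)c1 | intermediate
19 | 2,2,6-trimethyl-4H-1,3-dioxin-4-one | CC1=CC(=O)OC(C)(C)O1 | starting material
20 | lithium dienolate of 19 (lithium 2,2-dimethyl-6-methylidene-1,3-dioxin-4-olate) | [Li+].C=C1C=C([O-])OC(C)(C)O1 | intermediate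
21 | 6-{3-[2-(3,5-dimethoxyphenoxy)-3,4,5-trimethoxyphenoxy]-2-oxopropyl}-2,2-dimethyl-4H-1,3-dioxin-4-one | COc1cc(OC)cc(Oc2c(OCC(=O)CC3=CC(=O)OC(C)(C)O3)cc(OC)c(OC)c2OC)c1 | intermediate
22 | acylketene, 6-(AB aryloxy)-3,5-dioxohex-1-en-1-one | COc1cc(OC)cc(Oc2c(OCC(=O)CC(=O)C=C=O)cc(OC)c(OC)c2OC)c1 | intermediate
23 | 6-{[2-(3,5-dimethoxyphenoxy)-3,4,5-trimethoxyphenoxy]methyl}-4-hydroxy-2H-pyran-2-one | COc1cc(OC)cc(Oc2c(OCC3=CC(O)=CC(=O)O3)cc(OC)c(OC)c2OC)c1 | intermediate
24 | 4-bromo-6-{[2-(3,5-dimethoxyphenoxy)-3,4,5-trimethoxyphenoxy]methyl}-2H-pyran-2-one | COc1cc(OC)cc(Oc2c(OCC3=CC(Br)=CC(=O)O3)cc(OC)c(OC)c2OC)c1 | intermediate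
25 | key-step precursor, 2-pyrone with the aryloxy group of 11 on C4 and the (aryloxy)methyl group of 16 on C6 | COc1cc(OC)cc(Oc2c(OCC3=CC(Oc4c(Oc5c(OC)cc(Oc6c(Oc7c(OC)cc(Oc8c(OC)cc(OC)cc8OC)cc7OC)cc(OC)c(OC)c6OC)cc5OC)cc(OC)c(OC)c4OC)=CC(=O)O3)cc(OC)c(OC)c2OC)c1 | intermediate
26 | tert-butyl (2E)-3-(DEFGH aryloxy)-6-(AB aryloxy)-5-oxohex-2-enoate | CC(C)(C)OC(=O)/C=C(/Oc1c(Oc2c(OC)cc(Oc3c(Oc4c(OC)cc(Oc5c(OC)cc(OC)cc5OC)cc4OC)cc(OC)c(OC)c3OC)cc2OC)cc(OC)c(OC)c1OC)CC(=O)COc1cc(OC)c(OC)c(OC)c1Oc1cc(OC)cc(OC)c1 | intermediate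
27 | key-step product, octamer octadecamethyl ether (ring C = 2-(AB aryloxy)-5-(DEFGH aryloxy)benzene-1,3-diol) | COc1cc(OC)cc(Oc2c(Oc3c(O)cc(Oc4c(Oc5c(OC)cc(Oc6c(Oc7c(OC)cc(Oc8c(OC)cc(OC)cc8OC)cc7OC)cc(OC)c(OC)c6OC)cc5OC)cc(OC)c(OC)c4OC)cc3O)cc(OC)c(OC)c2OC)c1 | intermediate
28 | CNP0319661.0, free octamer with twenty hydroxyl groups | Oc1cc(O)cc(Oc2c(Oc3c(O)cc(Oc4c(Oc5c(O)cc(Oc6c(Oc7c(O)cc(Oc8c(O)cc(O)cc8O)cc7O)cc(O)c(O)c6O)cc5O)cc(O)c(O)c4O)cc3O)cc(O)c(O)c2O)c1 | target

Total step count: 15.
Longest linear sequence: 9 steps (1, 2, 3, 4, 5, 6, 13, 14, 15). The AB branch (7 to 12, then 13 to 15) is equally long.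

Steps most likely to fail

Step 14. The alkoxide may expel the pentamer aryloxide by addition–elimination at C4. The reaction may also stall in the equilibrium between ring-opened enolate and lactone without carbon acylation. The fallback uses known chemistry only and brings ring C in as a preformed arene. It sets out from 4. Baeyer–Villiger oxidation with mCPBA gives bromo aryl formate F1, and catalytic K2CO3 in MeOH gives bromo phenol F2. Chan–Lam coupling of F2 with commercial (3,5-dimethoxyphenyl)boronic acid (Cu(OAc)2, pyridine, CH2Cl2, air, rt) leaves the bromide untouched and gives ABC bromide F3. Ullmann coupling of F3 with phenol 11 under the conditions of step 5 gives octamer icosamethyl ether F4. BBr3 then cleaves all twenty methyl ethers, and the sequence comes back to the route at 28.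

Step 15. Cleavage of eighteen ethers may stop at mixtures of partly methylated products. The pyrogallol-type rings B, D and F may also be oxidised by air during aqueous isolation. The fallback changes the isolation strategy to derivatise, purify and release. It sets out from 27. After BBr3 treatment the mixture is quenched with MeOH, evaporated under argon and acetylated at once (Ac2O, pyridine) to octamer icosaacetate F5. This compound should be stable in air and can be chromatographed on silica, so under-cleaved material can be separated and resubmitted. Acid-catalysed transesterification (catalytic AcCl in degassed MeOH, 0 °C to rt) forms only volatile by-products and comes back to the route at 28.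

Step 5. The bulky, doubly ortho-substituted phenoxide of 8 may bind copper poorly. The electron-rich bromide may also react too slowly, so that reduction of the C–Br bond or oxidation of the phenol takes over at 100 °C. The fallback inverts the role of the aryl partner. It sets out from 4. Miyaura borylation (B2pin2, Pd(dppf)Cl2, KOAc, dioxane, 90 °C) gives pinacol boronate F6. Oxidative Chan–Lam coupling of F6 with 8 (Cu(OAc)2, B(OH)3, pyridine, MeCN, O2, 60 °C) is a coupling type that accepts phenols with two ortho substituents, and it comes back to the route at 9.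

Further compounds
F1 | step 14 | 6-(4-bromo-2,6-dimethoxyphenoxy)-2,3,4-trimethoxyphenyl formate | COc1cc(Oc2c(OC)cc(Br)cc2OC)c(OC=O)c(OC)c1OC
F2 | step 14 | 6-(4-bromo-2,6-dimethoxyphenoxy)-2,3,4-trimethoxyphenol | COc1cc(Oc2c(OC)cc(Br)cc2OC)c(O)c(OC)c1OC
F3 | step 14 | ABC bromide, 1-(4-bromo-2,6-dimethoxyphenoxy)-2-(3,5-dimethoxyphenoxy)-3,4,5-trimethoxybenzene | COc1cc(OC)cc(Oc2c(Oc3c(OC)cc(Br)cc3OC)cc(OC)c(OC)c2OC)c1
F4 | step 14 | octamer icosamethyl ether | COc1cc(OC)cc(Oc2c(Oc3c(OC)cc(Oc4c(Oc5c(OC)cc(Oc6c(Oc7c(OC)cc(Oc8c(OC)cc(OC)cc8OC)cc7OC)cc(OC)c(OC)c6OC)cc5OC)cc(OC)c(OC)c4OC)cc3OC)cc(OC)c(OC)c2OC)c1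
F5 | step 15 | octamer icosaacetate | CC(=O)Oc1cc(OC(C)=O)cc(Oc2c(Oc3c(OC(C)=O)cc(Oc4c(Oc5c(OC(C)=O)cc(Oc6c(Oc7c(OC(C)=O)cc(Oc8c(OC(C)=O)cc(OC(C)=O)cc8OC(C)=O)cc7OC(C)=O)cc(OC(C)=O)c(OC(C)=O)c6OC(C)=O)cc5OC(C)=O)cc(OC(C)=O)c(OC(C)=O)c4OC(C)=O)cc3OC(C)=O)cc(OC(C)=O)c(OC(C)=O)c2OC(C)=O)c1
F6 | step 5 | 6-[2,6-dimethoxy-4-(4,4,5,5-tetramethyl-1,3,2-dioxaborolan-2-yl)phenoxy]-2,3,4-trimethoxybenzaldehyde | COc1cc(Oc2c(OC)cc(B3OC(C)(C)C(C)(C)O3)cc2OC)c(C=O)c(OC)c1OC
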